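The data stem from a simulated flask for an exercise, and the scatter is random.

In a one-step world, Wy passes into WyXo with a single time constant, and the early yield is simply time over that constant. Maple and birch can test this.

| flask | Wy | Qa | remark | time | volume of the second phase over the first |
|---|---|---|---|---|---|
| maple | 0.40 M | 0.36 M | the very flask that is asked about, followed so far |  |  |
| birch | 0.40 M | 0.18 M | run made earlier |  |  |
| flask | 0.40 M | 0.360 M |  | 10 d | 0.50 |

| run | time / d | WyXo / % | Wy / % |
|---|---|---|---|
| maple | 0.417 | 0.9 | 99.9 |
| maple | 0.833 | 0.4 | 98.2 |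
| maple | 2.00 | 2.9 | 96.0 |
| maple | 5.00 | 9.2 | 92.3 |
| birch | 0.833 | 0 | 98.0 |
| birch | 2.50 | 2.1 | 96.8 |
| birch | 5.00 | 2.6 | 95.7 |
| birch | 8.00 | 8.0 | 91.2 |

(standard deviation of a reading: 1 percentage point)

- in the second phase: Qa; everything else is in the first
- charges count per volume of the first phase; a concentration in a rate is the amount of a species over the volume of its own phase; every rate counts per litre of the first phase
- the earlier runs hold the two phases in the same ratio of volumes as the flask asked about

* amount of WyXo at 10 d, in percent of the Wy charged
* part of the Wy charged that has reacted at 10 d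

The ledger comes first. In maple at 5.00 d, Wy has lost 7.70% and WyXo stands at 9.2%. In birch at 8.00 d, the entries are 8.80% and 8.0%. Two readings with a scatter of 1 percentage point can differ so, therefore I book each Wy lost as WyXo. I also assume that each WyXo takes one Qa, which makes Qa the limiting reagent in the asked flask, at 0.360 M against 0.40 M of Wy.

Time over yield gives 54.3 d in maple and 100 d in birch, about twice as long on half the Qa. So I let the time constant of Wy vary inversely with cQa. Both runs were charged with 0.40 M of Wy and cannot show the effect of cWy, so I assume the rate proportional to cWy as well. Scaling birch to maple's cQa and taking the mean gives τ = 52.2 d, the time constant of Wy at the starting rate with cQa and cWy as charged in the asked flask.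

First round, nothing used up: t/τ = 19.2%

Mean shares left over the run: Wy 90.4%, Qa 89.4%

Second round: (t/τ) × both shares = 15.5%

I commit to that figure for both WyXo and Wy reacted. The forecast stands higher, at 17.5% and 18%, judging that “both runs hint at acceleration”.

The asked flask gives 13.7% of WyXo, with 15.1% of Wy reacted.

    Xo ⇌ Qa, rate k1*([Xo] - [Qa]/K1) per volume of the first phase (partition coefficient = 11.0, kL = 0.0140 h⁻¹)
    Xo → Eb (k = 0.250 h⁻¹)
    Xo ⇌ Qi (K = 1.10, k = 0.550 h⁻¹)
    Wy + Xo → WyXo (k = 0.360 L mol⁻¹ h⁻¹)
    Wy → Ve (k = 6.30 × 10⁻⁵ h⁻¹)

At 10 d the asked flask has lost 0.160 M of Qa, of which WyXo holds 0.0547 M, Eb 0.103 M, Xo 0.00133 M and Qi 0.00147 M. With the flask's own end values, the mean shares become 77.7% for Qa and 92.5% for Wy, and τ gives 13.8%. The same τ with the end values of the neighbour flask, charged with 1.6 M of Wy, gives 14.2%, but that neighbour flask holds 6.93% of WyXo.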